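(All runs stem from a simulated flask from invented constants, noise included.)

**The vessels.** The runs made earlier stood in closed stirred flasks; the new set-ups are a closed flask, a flow tank and two dosed flasks.

| flask | substrate | reagent | remark | time |
|---|---|---|---|---|
| cedar | 10 mM | 30 mM | run made earlier |  |
| alder | 6.7 mM | 30 mM | run made earlier |  |
| birch | 15 mM | 30 mM | run made earlier |  |
| elm | 10 mM | 15 mM | run made earlier |  |
| autumn | 10 mM | 30.0 mM | everything together in a closed stirred flask, run for 80 min | 80 min |
| midnight | 10 mM | 30.0 mM | one stirred flow tank at steady state, fed with the mixture as stated, mean residence time 80 min |  |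
| spring | 10 mM (fed, over 64.0 min) | 30.0 mM | a stirred flask in which substrate is dosed at a steady rate over 64.0 min without added volume, worked up at 80 min | 80 min |
| winter | 10 mM | 30.0 mM (fed, over 64.0 min) | all but reagent at the start; reagent goes in evenly over 64.0 min, the run ends at 80 min | 80 min |

| run | time / min | bis adduct / % | substrate / % |
|---|---|---|---|
| cedar | 12.0 | 22 | 6 |
| cedar | 25.0 | 31 | 0 |
| cedar | 40.0 | 33 | 3 |
| cedar | 50.0 | 31 | 1 |
| cedar | 60.0 | 39 | 0 |
| cedar | 80.0 | 30 | 0 |
| alder | 5.00 | 10 | 24 |
| alder | 8.00 | 22 | 11 |
| alder | 15.0 | 31 | 4 |
| alder | 25.0 | 40 | 2 |
| alder | 40.0 | 41 | 0 |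
| alder | 60.0 | 41 | 4 |
| birch | 10.0 | 20 | 6 |
| birch | 20.0 | 21 | 0 |
| birch | 30.0 | 25 | 4 |
| birch | 40.0 | 25 | 2 |
| birch | 50.0 | 26 | 2 |
| birch | 60.0 | 26 | 2 |
| elm | 12.0 | 5 | 10 |
| elm | 25.0 | 16 | 5 |
| elm | 40.0 | 20 | 1 |
| elm | 50.0 | 18 | 0 |
| elm | 60.0 | 19 | 4 |

(standard deviation of a reading: 2 percentage points)

- the stated concentrations are those of everything mixed, before any reaction; amounts are the same in each set-up
- the feed brings no volume worth counting
- the earlier runs were made in a closed, stirred flask

- the set-up with the highest amount of bis adduct at the outlet or at the end, in percent of the substrate put in ("none" if the first two lie within 2 percentage points) (autumn / midnight / spring / winter / none)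
- amount of bis adduct at the outlet or at the end, in percent of the substrate put in, autumn
- amount of bis adduct at the outlet or at the end, in percent of the substrate put in, midnight
- amount of bis adduct at the outlet or at the end, in percent of the substrate put in, spring
- amount of bis adduct at the outlet or at the end, in percent of the substrate put in, winter

**The balance.** In cedar, substrate is the limiting reagent, at 10 mM against 30 mM of reagent, so its balance is the one to write. Cedar's substrate reads 0% at 80.0 min, while its bis adduct levels near 33%, so about 67.0% of the charge went elsewhere. That plateau reads 26%, 33% and 41% for charges of 15 mM, 10 mM and 6.7 mM, so less substrate loses less.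

**Two extremes.** One extreme is the whole charge at once, which is autumn, a repeat of cedar, so about 33%. The other is substrate used as it arrives, with [substrate] near zero, where the balance allows up to the whole charge. In [substrate], spring and the tank lie between these two, above zero and below the charge, while winter starts with the whole substrate charge, as autumn does.

**Standing substrate.** Cedar's 6% at 12.0 min gives a rough disappearance constant of 0.234 min⁻¹. Spring's feed divided by it gives 0.666 mM: this is standing substrate, the level at which substrate used per minute equals substrate fed per minute, a quasi-steady state. The tank's balance gives 0.506 mM. Both levels lie below alder's charge. This reckoning commits to these levels, not to a yield, since the runs do not show what substrate is lost with.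

**The forecast.** It names spring as best, with 33% for autumn, 41% for midnight, 52% for spring and 16% for winter, on the ground that “Low standing intermediate and ample reagent therefore favour bis adduct”.

**The result.**

    substrate + reagent → single product + released group (k = 5.20 M⁻¹ min⁻¹)
    reagent + single product ⇌ bis adduct + released group (K = 9.10, k = 6.60 M⁻¹ min⁻¹)
    2 substrate → homo dimer (k = 16.0 M⁻¹ min⁻¹)
    substrate + bis adduct → side product (k = 45.0 M⁻¹ min⁻¹)

Autumn gives the most, 32.8%, against 24.8% for spring and 11.6% for winter. Spring's substrate stands at 6.94% at 40.0 min, against 6.66% reckoned. With substrate as charged, the half-life of bis adduct against it is 1.5 min, shorter than the 4.4 min of substrate on reagent. At standing substrate that half-life becomes 23.1 min in spring, shorter than the 64.0 min of dosing, and spring ends with 61.8% side product; at the tank's level it is 30.4 min, shorter than the 80 min of residence, and midnight gives 14.5%.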